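**Numbering used throughout:** 1 methyl ester of ring B (starting material), 2 ring B acid, 3 ring B benzyl ester, 4 but-2-ynoic acid, 5 aryl ynoate (precursor of the key step), 6 methyl acetoacetate, 7 enol ether, 8 lithium dienolate, 9 silyloxy diene, 10 silylated ynoate, 11 cycloadduct, 12 depside benzyl ester (product of the key step), 13 formylated depside benzyl ester, 14 baeomycesic acid.

## Analysis of the target

Baeomycesic acid (14) is a depside: two benzene rings joined by a single aryl ester, with no stereocentre and no double-bond geometry, so the problem is one of regiochemistry and chemoselectivity. Ring A carries the depside carbonyl at a1, a hydroxyl at a2, a formyl group at a3, a methoxy group at a4, hydrogen at a5 and a methyl group at a6. Ring B carries the carboxylic acid at b1, a hydroxyl at b2, methyl at b3, the ester oxygen at b4, hydrogen at b5 and methyl at b6. The sensitive groups are the aryl ester (cleaved by alkoxides and amines), the aldehyde, and the salicylic acid of ring B, which loses CO2 when heated or kept in acid. The a4 oxygen must end up methylated while the a2 and b2 oxygens stay free. The classical difficulty is the ester bond itself: the a1 carboxyl is flanked by the a2 oxygen and the a6 methyl group, and the b4 phenol has an ortho methyl group. The strategy rests on the a2/a4 oxygens of ring A standing 1,3 to each other. Read this way, a2–a3–a4–a5 is a 1,3-dioxygenated four-carbon diene unit and a1–a6, with its carbonyl and methyl substituents, is a but-2-ynoate. Ring B needs no construction, since its methyl ester 1 can be bought.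

## Retrosynthetic reasoning

**14 to 13.** The last bond cut is the O–benzyl bond of a b1 benzyl ester. A free salicylic acid would not survive the base-mediated steps and would quench the diene, so the acid stays masked until the end. The forward reaction is a hydrogenolysis that must spare the aldehyde and the aryl ester.

**13 to 12.** The a3–CHO bond is cut next. An aldehyde cannot be carried through the cycloaddition, because a silyl ketene acetal would add to it. In 12, a3 is the only unsubstituted carbon ortho to a phenol: both neighbours of the b2 hydroxyl are occupied, and a5 and b5 are para positions. An ortho-directed formylation through a metal phenoxide therefore has a single site.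

**12 to 5 and 9.** This is the central disconnection: the a1–a2 and a5–a6 bonds are cut. It gives the aryl ynoate 5, in which the depside ester bond already exists, and the diene 9, whose carbons become a2 to a5. Cutting here rather than at the ester bond avoids joining a di-ortho-substituted benzoic acid to a hindered phenol. It also delivers the two ring A oxygens already differentiated, a4 from the enol ether and a2 from the silyl ketene acetal, so ring A needs no protecting group. The forward reaction must pair the nucleophilic CH2 end of 9 with the methyl-bearing carbon of the triple bond and then aromatise with loss of the a2 methoxy group. Because 5 carries a free b2 hydroxyl, it is silylated in the flask to 10 before the diene is added, and the cycloadduct 11 is not isolated.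

**5 to 3 and 4.** The bond between the b4 oxygen and the ynoate carbonyl is cut. The acid 4 is unhindered, and in 3 only the b4 hydroxyl is free of a hydrogen bond to the ester carbonyl, so a mild carbodiimide esterification should be selective.

**3 to 2 to 1.** The benzyl ester is traced to the acid 2 and that to the commercial methyl ester 1. The exchange is needed because a methyl ester could not be removed at the end without breaking the depside link.

**9 to 8 to 7 to 6.** The diene is the O-silylated form of the extended enolate 8 of the enol ether 7, which comes from the β-keto ester 6 by O-methylation of its ketone.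

## Alternatives that were turned down

**Alternative 1:** Ring B is taken back below the aromatic oxidation level by cutting b1–b6 and b3–b4, which leads to benzyl 3-oxopentanoate (A1) and benzyl (E)-but-2-enoate (A2).
- Forward key step: the doubly activated methylene of A1 adds to A2 (Michael addition), and the α-carbon on the ethyl side of the ketone then closes onto the crotonate ester (Dieckmann condensation) to give the dione A3. A3 would be dehydrogenated to 3 and esterified at b4 with the preformed ring A acid A4.
- For: robust anionic chemistry from very cheap acyclic esters; each step is more certain than a thermal cycloaddition.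
- Against: it builds a ring that can be bought in aromatic form as 1. It needs an extra aromatisation step under conditions that threaten a benzyl ester, and the alkoxide base must match the benzyl esters to avoid scrambling. Above all it leaves the real problem untouched: A4 has to be made separately, and its di-ortho-substituted, aldehyde-bearing carboxyl must still be joined to a hindered phenol.
- Comparison: stronger on the reliability of its ring-forming step. The chosen strategy forms the ester bond from an unhindered acid and builds ring A with its oxygens already differentiated. Reaching 3 takes two steps either way, so nothing is saved.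

**Alternative 2:** Both bonds of the depside carbonyl are cut (a1–C(=O) and C(=O)–O at b4), so the carbonyl carbon comes from carbon monoxide (A6), ring A from the aryl iodide A5 and ring B from 3.
- Forward key step: oxidative addition of the C–I bond of A5 to zerovalent palladium (from Pd(OAc)2 and a wide-bite-angle diphosphine), insertion of A6, and capture of the acylpalladium by the b4 phenoxide in the presence of an amine base, giving A7. Acid removal of the methoxymethyl ether and hydrogenolysis would follow.
- For: highly convergent. The aldehyde arrives in place, so no late formylation is needed, and no benzoic acid has to be activated.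
- Against: the iodide at a1 is flanked by an alkoxy and a methyl group, and the hindered acylpalladium must be trapped by a weakly nucleophilic, ortho-substituted phenol; reduction and decarbonylation compete. A free aldehyde is exposed to palladium, A6 and amine. A5 requires a multi-step synthesis in which iodination must choose a1 over a5, and ring A needs a protecting group that is later removed with acid.
- Comparison: stronger on convergence and on avoiding the formylation. The chosen strategy needs no protecting group on ring A and makes its substitution pattern in one step from a diene available in two steps from 6; its risk sits in one thermal step that can be run with excess diene.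

**Alternative 3:** Ring B is dismantled by benzannulation logic, cutting b1–b2, b2–b3, b4–b5 and b5–b6, which leads to the diazo ketone A8 and the ynol ester A10 of a protected ring A acid.
- Forward key step: irradiation of A8 causes a Wolff rearrangement to the vinylketene A9, which adds to the triple bond of A10 in a [2+2] cycloaddition. The vinylcyclobutenone opens (4π) to a dienylketene, which closes (6π) and tautomerises to the phenol A11. Hydrogenolysis and acetal hydrolysis would then give 14.
- For: all six substituents of ring B arrive regiodefined in one operation, the b2 hydroxyl appears free, and the ester C–O bond exists before the ring is formed.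
- Against: alkynyl carboxylates are rare, are reached through alkynyliodonium salts, rearrange and hydrolyse easily, and are much weaker ketenophiles than the alkoxy- and siloxyalkynes for which this benzannulation is established. A8 needs diazo chemistry. The ring A acid must still be built and protected twice, and the ring being constructed is the one that can be bought.
- Comparison: it shares the idea of making the ester first and growing a ring onto it, but applies it to the easy half of the molecule and leaves ring A to conventional synthesis. It would be several steps longer than the eight of the chosen route, which spends its ring-forming step on ring A, where the substitution problem lies.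

Key step: step 6

## Route

Assumption: the geometry of the ketene acetal double bond of 9 is not defined and does not matter, because that carbon becomes aromatic; the ketal carbon of 11 is formed racemic and is lost in the same step.

**Step 1**
Reactants: 1 methyl 2,4-dihydroxy-3,6-dimethylbenzoate
Product: 2 2,4-dihydroxy-3,6-dimethylbenzoic acid
Conditions: conc. H2SO4, 0 °C to rt, short contact; then ice/water, filter cold
Reagents that add atoms: water, O
Why: Ester hydrolysis by acyl–oxygen fission through an acylium ion (AAC1); the carbonyl is flanked by the b2 hydroxyl and the b6 methyl group and is pushed by two ring oxygens, so it ionises in cold concentrated acid and is trapped by water on quenching, while the cold, short contact limits sulfonation at b5 and loss of CO2.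

**Step 2**
Reactants: 2 2,4-dihydroxy-3,6-dimethylbenzoic acid
Product: 3 benzyl 2,4-dihydroxy-3,6-dimethylbenzoate
Conditions: BnBr, KHCO3, DMF, rt
Reagents that add atoms: benzyl bromide, BrCc1ccccc1
Why: Carboxylate O-alkylation (SN2); KHCO3 deprotonates only the carboxylic acid, so the benzyl group goes on the carboxylate and both phenols stay free.

**Step 3**
Reactants: 3 benzyl 2,4-dihydroxy-3,6-dimethylbenzoate; 4 but-2-ynoic acid
Product: 5 benzyl 4-(but-2-ynoyloxy)-2-hydroxy-3,6-dimethylbenzoate
Conditions: DCC, DMAP (cat.), CH2Cl2, 0 °C
Reagents that add atoms: none
Why: Steglich esterification; the b4 hydroxyl is the only phenol not held in a hydrogen bond to the ester carbonyl and not flanked on both sides, the acid is unhindered, and low temperature with little DMAP limits conjugate addition to the ynoate.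

**Step 4**
Reactants: 6 methyl acetoacetate
Product: 7 methyl (E)-3-methoxybut-2-enoate
Conditions: HC(OMe)3, conc. H2SO4 (cat.), neat, rt; then distil
Reagents that add atoms: trimethyl orthoformate, COC(OC)OC
Why: Acid-catalysed ketalisation of the ketone by the orthoester and loss of methanol on distillation (enol ether formation from a β-keto ester) should give the more stable (E)-enol ether.

**Step 5**
Reactants: 7 methyl (E)-3-methoxybut-2-enoate
Product: 9 1,3-dimethoxy-1-(trimethylsilyloxy)buta-1,3-diene, via lithium dienolate 8 (not isolated)
Conditions: LiN(iPr)2 (commercial solution), THF, −78 °C; then Me3SiCl, −78 °C to rt; pentane, filter under N2, distil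
Reagents that add atoms: chlorotrimethylsilane, C[Si](C)(C)Cl
Why: Kinetic γ-deprotonation of the β-methoxy enoate gives the extended enolate 8, which is silylated on oxygen (silyl ketene acetal formation); a non-aqueous work-up is used because 9 hydrolyses readily.

**Step 6**
Reactants: 5 benzyl 4-(but-2-ynoyloxy)-2-hydroxy-3,6-dimethylbenzoate; 9 1,3-dimethoxy-1-(trimethylsilyloxy)buta-1,3-diene
Product: 12 benzyl 2-hydroxy-4-(2-hydroxy-4-methoxy-6-methylbenzoyloxy)-3,6-dimethylbenzoate, via silylated ynoate 10 (not isolated), via cycloadduct 11 (not isolated)
Conditions: N,O-bis(trimethylsilyl)acetamide (1.5 equiv), toluene, 60 °C; then 9 (3 equiv), 110 °C, sealed tube; then 1 M HCl, THF, rt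
Reagents that add atoms: none
Why: This is a [4+2] cycloaddition of an electron-rich 1,1,3-trioxygenated diene with an electron-poor acetylenic ester followed by aromatisation, the established route from Brassard-type dienes to 4-alkoxysalicylates. The b2 hydroxyl of 5 is first capped in the flask as the trimethylsilyl ether 10, so that no acidic proton remains to destroy the ketene acetal, and the excess silylating agent also traps the methanol released later. The diene HOMO has its largest coefficient at the CH2 terminus and the ynoate LUMO at the methyl-bearing β-carbon, so the concerted but asynchronous addition (in the limit a Michael addition followed by closure of the ester α-carbon onto the ketene acetal carbon) forms a5–a6 ahead of a1–a2 and closes the six-membered ring A as the cyclohexa-1,4-diene 11. The aryl ester lowers the LUMO more than an alkyl ester would, which offsets the retarding β-methyl group. In 11 the a2 carbon is a mixed methyl silyl ketal standing 1,4 to the a5 methylene, and loss of methanol across these positions, on heating or on the acid work-up, gives the benzene ring; hydrolysis of the two silyl ethers then frees the a2 and b2 phenols. Methanol rather than silanol should leave, because either protonation of the more basic methoxy oxygen or prior desilylation to a hemiketal ends in expulsion of the methoxy group, so the a2 oxygen stays as the phenol and the a4 enol ether oxygen stays methylated. The only stereocentre formed, the ketal carbon of 11, is racemic and disappears on aromatisation; the selectivity the step needs is regiochemical, and the polarisation of both partners secures it.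

**Step 7**
Reactants: 12 benzyl 2-hydroxy-4-(2-hydroxy-4-methoxy-6-methylbenzoyloxy)-3,6-dimethylbenzoate
Product: 13 benzyl 4-(3-formyl-2-hydroxy-4-methoxy-6-methylbenzoyloxy)-2-hydroxy-3,6-dimethylbenzoate
Conditions: MgCl2 (anhydrous), Et3N, (CH2O)n, THF, reflux; then 1 M HCl
Reagents that add atoms: formaldehyde (as paraformaldehyde), C=O
Why: Magnesium-mediated ortho-formylation of a phenol (Casnati–Skattebøl): the magnesium phenoxide delivers coordinated formaldehyde to the ortho carbon and a second formaldehyde oxidises the hydroxymethyl group by hydride transfer. a3 is the only free carbon ortho to a phenol and is also activated by the a4 methoxy group, and both ester carbonyls are deactivated towards alkoxide by their ortho phenoxides and their two ortho substituents.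

**Step 8**
Reactants: 13 benzyl 4-(3-formyl-2-hydroxy-4-methoxy-6-methylbenzoyloxy)-2-hydroxy-3,6-dimethylbenzoate
Product: 14 baeomycesic acid, 4-(3-formyl-2-hydroxy-4-methoxy-6-methylbenzoyloxy)-2-hydroxy-3,6-dimethylbenzoic acid
Conditions: H2 (1 atm), 10% Pd/C, EtOAc, rt; stop after one equivalent of H2
Reagents that add atoms: none
Why: Hydrogenolysis of a benzyl ester; the aldehyde is hydrogen-bonded to the a2 hydroxyl and flanked by two oxygen substituents, so it should be reduced much more slowly than the benzylic C–O bond is cleaved, and the aryl ester is inert.

## Compound list

1 | methyl 2,4-dihydroxy-3,6-dimethylbenzoate | Cc1cc(O)c(C)c(O)c1C(=O)OC | starting material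
2 | 2,4-dihydroxy-3,6-dimethylbenzoic acid | Cc1cc(O)c(C)c(O)c1C(=O)O | intermediate
3 | benzyl 2,4-dihydroxy-3,6-dimethylbenzoate | Cc1cc(O)c(C)c(O)c1C(=O)OCc1ccccc1 | intermediate
4 | but-2-ynoic acid | CC#CC(=O)O | starting material
5 | benzyl 4-(but-2-ynoyloxy)-2-hydroxy-3,6-dimethylbenzoate | CC#CC(=O)Oc1cc(C)c(C(=O)OCc2ccccc2)c(O)c1C | intermediate
6 | methyl acetoacetate | COC(=O)CC(C)=O | starting material
7 | methyl (E)-3-methoxybut-2-enoate | CO/C(C)=C/C(=O)OC | intermediate
8 | lithium 1,3-dimethoxybuta-1,3-dien-1-olate | [Li+].C=C(OC)C=C(OC)[O-] | intermediate
9 | 1,3-dimethoxy-1-(trimethylsilyloxy)buta-1,3-diene | C=C(OC)C=C(OC)O[Si](C)(C)C | intermediate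
10 | benzyl 4-(but-2-ynoyloxy)-3,6-dimethyl-2-(trimethylsilyloxy)benzoate | CC#CC(=O)Oc1cc(C)c(C(=O)OCc2ccccc2)c(O[Si](C)(C)C)c1C | intermediate
11 | benzyl 4-{[4,6-dimethoxy-2-methyl-6-(trimethylsilyloxy)cyclohexa-1,4-dien-1-yl]carbonyloxy}-3,6-dimethyl-2-(trimethylsilyloxy)benzoate (racemic) | COC1=CC(OC)(O[Si](C)(C)C)C(C(=O)Oc2cc(C)c(C(=O)OCc3ccccc3)c(O[Si](C)(C)C)c2C)=C(C)C1 | intermediate
12 | benzyl 2-hydroxy-4-(2-hydroxy-4-methoxy-6-methylbenzoyloxy)-3,6-dimethylbenzoate | COc1cc(C)c(C(=O)Oc2cc(C)c(C(=O)OCc3ccccc3)c(O)c2C)c(O)c1 | intermediate
13 | benzyl 4-(3-formyl-2-hydroxy-4-methoxy-6-methylbenzoyloxy)-2-hydroxy-3,6-dimethylbenzoate | COc1cc(C)c(C(=O)Oc2cc(C)c(C(=O)OCc3ccccc3)c(O)c2C)c(O)c1C=O | intermediate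
14 | baeomycesic acid | COc1cc(C)c(C(=O)Oc2cc(C)c(C(=O)O)c(O)c2C)c(O)c1C=O | target

## Step count and uncertain steps

Total: 8 steps. Longest linear sequence: 6 steps (steps 1, 2, 3, 6, 7, 8); the diene branch (steps 4 and 5) joins at step 6.

**Step 6 (key step).** The diene may be lost faster than it reacts, by proton or silyl transfer from any hydroxyl left unsilylated and by thermal decomposition, because the β-methyl group slows the ynoate. Conjugate addition may also stop short of ring closure, and the ketal may ionise in the wrong sense and leave a methyl ether at a2. Fallback: the benzannulation is given up and the ester bond is made in the classical way. Setting out from 3, the b4 hydroxyl is acylated with 2-hydroxy-4-methoxy-6-methylbenzoic acid F1, a known lichen acid obtained from a natural-product supplier, through its mixed anhydride with trifluoroacetic anhydride in toluene at rt. This returns to the route at 12.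

**Step 7.** The magnesium methoxide formed in the redox stage may cleave the depside ester by transesterification, and the hydroxymethylation may be slow because the a2 phenoxide is conjugated to the ester. Fallback: from 12, an electrophilic formylation under non-basic conditions (Rieche formylation: dichloromethyl methyl ether, TiCl4, CH2Cl2, −78 to 0 °C, then aqueous acid), in which the titanium chelate of the a2 oxygen and the depside carbonyl directs attack to a3. This gives 13 directly.

**Step 8.** Over-reduction of the formyl group to the hydroxymethyl or methyl stage may accompany the hydrogenolysis. Fallback: the carboxyl protecting group is changed to one removed without hydrogen.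
- From 2, allyl bromide and KHCO3 in DMF give allyl 2,4-dihydroxy-3,6-dimethylbenzoate F2.
- Esterification with 4 as in step 3 gives allyl 4-(but-2-ynoyloxy)-2-hydroxy-3,6-dimethylbenzoate F3.
- The cycloaddition with 9 as in step 6 gives allyl 2-hydroxy-4-(2-hydroxy-4-methoxy-6-methylbenzoyloxy)-3,6-dimethylbenzoate F4.
- Formylation as in step 7 gives allyl 4-(3-formyl-2-hydroxy-4-methoxy-6-methylbenzoyloxy)-2-hydroxy-3,6-dimethylbenzoate F5.
- Deallylation with Pd(PPh3)4 (zerovalent palladium) and phenylsilane in CH2Cl2 at rt, conditions that touch neither the aldehyde nor the aryl ester, returns to the route at 14.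

**Step 1.** Sulfonation at b5 in the concentrated acid and loss of CO2 from the acid during the quench may lower the return. Fallback: the methyl group is removed by SN2 attack of iodide (LiI, ethyl acetate, reflux), which gives lithium 2,4-dihydroxy-3,6-dimethylbenzoate F6 without passing through the free acid in a protic medium. F6 is benzylated directly with benzyl bromide in DMF and returns to the route at 3.

## Further compounds

F1 | step 6 | 2-hydroxy-4-methoxy-6-methylbenzoic acid | COc1cc(C)c(C(=O)O)c(O)c1
F0 | step 7 | none | none
F2 | step 8 | allyl 2,4-dihydroxy-3,6-dimethylbenzoate | C=CCOC(=O)c1c(C)cc(O)c(C)c1O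
F3 | step 8 | allyl 4-(but-2-ynoyloxy)-2-hydroxy-3,6-dimethylbenzoate | CC#CC(=O)Oc1cc(C)c(C(=O)OCC=C)c(O)c1C
F4 | step 8 | allyl 2-hydroxy-4-(2-hydroxy-4-methoxy-6-methylbenzoyloxy)-3,6-dimethylbenzoate | COc1cc(C)c(C(=O)Oc2cc(C)c(C(=O)OCC=C)c(O)c2C)c(O)c1
F5 | step 8 | allyl 4-(3-formyl-2-hydroxy-4-methoxy-6-methylbenzoyloxy)-2-hydroxy-3,6-dimethylbenzoate | COc1cc(C)c(C(=O)Oc2cc(C)c(C(=O)OCC=C)c(O)c2C)c(O)c1C=O
F6 | step 1 | lithium 2,4-dihydroxy-3,6-dimethylbenzoate | [Li+].Cc1cc(O)c(C)c(O)c1C(=O)[O-]
A1 | alternative 1 | benzyl 3-oxopentanoate | CCC(=O)CC(=O)OCc1ccccc1
A2 | alternative 1 | benzyl (E)-but-2-enoate | C/C=C/C(=O)OCc1ccccc1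
A3 | alternative 1 | benzyl 3,6-dimethyl-2,4-dioxocyclohexane-1-carboxylate | CC1CC(=O)C(C)C(=O)C1C(=O)OCc1ccccc1
A4 | alternative 1 | 3-formyl-2-hydroxy-4-methoxy-6-methylbenzoic acid | COc1cc(C)c(C(=O)O)c(O)c1C=O
A5 | alternative 2 | 3-iodo-6-methoxy-2-(methoxymethoxy)-4-methylbenzaldehyde | COCOc1c(I)c(C)cc(OC)c1C=O
A6 | alternative 2 | carbon monoxide | [C-]#[O+]
A7 | alternative 2 | benzyl 4-[3-formyl-4-methoxy-2-(methoxymethoxy)-6-methylbenzoyloxy]-2-hydroxy-3,6-dimethylbenzoate | COCOc1c(C(=O)Oc2cc(C)c(C(=O)OCc3ccccc3)c(O)c2C)c(C)cc(OC)c1C=O
A8 | alternative 3 | benzyl (E)-5-diazo-3-methyl-4-oxopent-2-enoate | C/C(=C\C(=O)OCc1ccccc1)C(=O)C=[N+]=[N-]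
A9 | alternative 3 | benzyl (E)-3-methyl-5-oxopenta-2,4-dienoate | C/C(C=C=O)=C\C(=O)OCc1ccccc1
A10 | alternative 3 | prop-1-ynyl 2-(benzyloxy)-3-(1,3-dioxolan-2-yl)-4-methoxy-6-methylbenzoate | CC#COC(=O)c1c(C)cc(OC)c(C2OCCO2)c1OCc1ccccc1
A11 | alternative 3 | benzyl 4-[2-(benzyloxy)-3-(1,3-dioxolan-2-yl)-4-methoxy-6-methylbenzoyloxy]-2-hydroxy-3,6-dimethylbenzoate | COc1cc(C)c(C(=O)Oc2cc(C)c(C(=O)OCc3ccccc3)c(O)c2C)c(OCc2ccccc2)c1C1OCCO1
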